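**Retrosynthetic overview**
1. Target ⇒ cleave the C15 silyl ether; the C8 ester comes from a Mitsunobu inversion of the (8R)-alcohol of the bicyclic core with (Z)-2-(acetoxymethyl)but-2-enoic acid (made from crotonaldehyde).
2. Bicyclic core ⇒ an acyclic aldehyde carrying a 2-(bromomethyl)acrylate ester on O6: in one flask the five-membered lactone ring closes first (ring-closing metathesis, C7=C11, giving a bromomethyl butenolide) and the ten-membered carbocycle second (indium-mediated vinylogous Barbier allylation, C7–C8 bond, which also creates C7, C8 and the exocyclic methylene).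
3. Acyclic precursor ⇒ (E)-selective Horner–Wadsworth–Emmons union at C3=C4 of an aldehyde from (R)-linalool (C1–C3, C8–C10, C14) with a vinyl lactone phosphonate from (R)-2-vinyloxirane and triethyl phosphonoacetate (C4–C7, C15); C11–C13 come from 2-(bromomethyl)acrylic acid.
4. Stereocontrol: C10 from linalool, C6 from the epoxide, C7 and C8 in the ring closure (anti attack on the butenolide, chair transition state), C8 then inverted during ester formation.

Assumption: commercial (R)-(−)-linalool is taken as enantiopure; locants C1–C15 follow germacrane numbering of the target (C6 bears the lactone oxygen, C8 the ester, C10 the tertiary hydroxyl, C15 is the CH2OH carbon, C13 the exocyclic CH2).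

**Route**

Step 1
Reactants: 1 rac-2-vinyloxirane (racemic butadiene monoepoxide)
Product: 2 (R)-2-vinyloxirane
Conditions: (R,R)-(salen)Co(OAc) (0.5 mol %; salen = N,N′-bis(3,5-di-tert-butylsalicylidene)cyclohexane-1,2-diaminate), H2O (0.55 equiv), neat, 0 → 25 °C; distil
Reagents that add atoms: none
Why: Jacobsen hydrolytic kinetic resolution, in which the chiral cobalt–salen catalyst (the enantiomer that hydrates the (S)-epoxide faster) converts the unwanted enantiomer into the diol, so the volatile (R)-epoxide carrying the future C6 stereocentre is recovered in high ee.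

Step 2
Reactants: 2 (R)-2-vinyloxirane; 3 triethyl phosphonoacetate
Product: 4 diethyl [(5S)-5-ethenyl-2-oxooxolan-3-yl]phosphonate (both C3 epimers)
Conditions: NaOEt (1.05 equiv), EtOH, 0 → 78 °C; aq NH4Cl
Reagents that add atoms: none
Why: Malonate-type alkylation–lactonisation, in which the stabilised phosphonoacetate anion opens the epoxide by SN2 attack at the unsubstituted CH2 terminus and the alkoxide closes the γ-lactone on the ethyl ester, leaving the C–O stereocentre untouched (the descriptor changes to S only through CIP priorities).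

Step 3
Reactants: 5 (R)-(−)-linalool
Product: 7 (3R)-3,7-dimethyloct-6-ene-1,3-diol, via B-alkyl-9-BBN adduct 6 (not isolated)
Conditions: 9-BBN (2.2 equiv), THF, 0 → 25 °C; then NaOH, H2O2, 0 → 25 °C
Reagents that add atoms: hydrogen peroxide (OO)
Why: Chemoselective anti-Markovnikov hydroboration–oxidation, in which 9-BBN adds only to the monosubstituted vinyl group and not to the trisubstituted alkene, placing oxygen on the future C8 without touching the carbinol stereocentre (C10).

Step 4
Reactants: 7 (3R)-3,7-dimethyloct-6-ene-1,3-diol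
Product: 8 (4R)-2,2,4-trimethyl-4-(4-methylpent-3-en-1-yl)-1,3-dioxane
Conditions: 2,2-dimethoxypropane, PPTS (cat.), CH2Cl2, 25 °C
Reagents that add atoms: 2,2-dimethoxypropane (COC(C)(C)OC)
Why: Acid-catalysed transketalisation (isopropylidene ketal formation) masks the primary and the tertiary hydroxyl together as a 1,3-dioxane that has no acetal C–H and therefore survives ozone, base and hydride.

Step 5
Reactants: 8 (4R)-2,2,4-trimethyl-4-(4-methylpent-3-en-1-yl)-1,3-dioxane
Product: 10 3-[(4R)-2,2,4-trimethyl-1,3-dioxan-4-yl]propanal, via secondary ozonide 9 (not isolated)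
Conditions: O3, CH2Cl2, −78 °C; then PPh3, −78 → 25 °C
Reagents that add atoms: ozone (O=[O+][O-])
Why: Ozonolysis with reductive work-up cleaves the only alkene present to the C3 aldehyde and acetone.

Step 6
Reactants: 10 3-[(4R)-2,2,4-trimethyl-1,3-dioxan-4-yl]propanal; 4 diethyl [(5S)-5-ethenyl-2-oxooxolan-3-yl]phosphonate
Product: 11 (3E,5S)-5-ethenyl-3-{3-[(4R)-2,2,4-trimethyl-1,3-dioxan-4-yl]propylidene}oxolan-2-one
Conditions: LiCl (1.2 equiv), DBU (1.1 equiv), MeCN, 0 → 25 °C
Reagents that add atoms: none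
Why: Horner–Wadsworth–Emmons olefination under Masamune–Roush conditions, in which the stabilised lactone phosphonate gives mainly the (E)-alkylidene lactone (chain trans to C=O), fixing the C3=C4 geometry of the target while the ketal keeps the tertiary hydroxyl from adding to the new enoate.

Step 7
Reactants: 11 (3E,5S)-5-ethenyl-3-{3-[(4R)-2,2,4-trimethyl-1,3-dioxan-4-yl]propylidene}oxolan-2-one
Product: 12 (2E)-2-[(2S)-2-hydroxybut-3-en-1-yl]-5-[(4R)-2,2,4-trimethyl-1,3-dioxan-4-yl]pent-2-en-1-ol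
Conditions: i-Bu2AlH (4.5 equiv), CH2Cl2, −78 → 0 °C; aq KNaC4H4O6 (potassium sodium tartrate)
Reagents that add atoms: none
Why: Hydride reduction of a lactone to a diol, in which i-Bu2AlH reduces the α-alkylidene lactone in the 1,2-sense through the lactol to the C15 primary allylic alcohol and the C6 secondary allylic alcohol without touching the alkene geometry or the ketal.

Step 8
Reactants: 12 (2E)-2-[(2S)-2-hydroxybut-3-en-1-yl]-5-[(4R)-2,2,4-trimethyl-1,3-dioxan-4-yl]pent-2-en-1-ol
Product: 13 (3S,5E)-5-{[(tert-butyldiphenylsilyl)oxy]methyl}-8-[(4R)-2,2,4-trimethyl-1,3-dioxan-4-yl]octa-1,5-dien-3-ol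
Conditions: TBDPSCl (1.05 equiv), imidazole, CH2Cl2, 0 °C
Reagents that add atoms: tert-butyl(chloro)diphenylsilane (CC(C)(C)[Si](Cl)(c1ccccc1)c1ccccc1)
Why: Chemoselective silylation, in which the bulky silyl chloride reacts with the primary allylic hydroxyl (C15) much faster than with the secondary one (C6).

Step 9
Reactants: 13 (3S,5E)-5-{[(tert-butyldiphenylsilyl)oxy]methyl}-8-[(4R)-2,2,4-trimethyl-1,3-dioxan-4-yl]octa-1,5-dien-3-ol; 14 2-(bromomethyl)acrylic acid
Product: 15 (3S,5E)-5-{[(tert-butyldiphenylsilyl)oxy]methyl}-8-[(4R)-2,2,4-trimethyl-1,3-dioxan-4-yl]octa-1,5-dien-3-yl 2-(bromomethyl)prop-2-enoate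
Conditions: DCC (1.2 equiv), DMAP (0.05 equiv), CH2Cl2, −20 → 0 °C
Reagents that add atoms: none
Why: Steglich esterification, in which carbodiimide activation acylates the only free (secondary allylic) hydroxyl with retention at C6, while low temperature and only catalytic DMAP limit substitution of the allylic bromide.

Step 10
Reactants: 15 (3S,5E)-5-{[(tert-butyldiphenylsilyl)oxy]methyl}-8-[(4R)-2,2,4-trimethyl-1,3-dioxan-4-yl]octa-1,5-dien-3-yl 2-(bromomethyl)prop-2-enoate
Product: 16 (3S,5E,9R)-5-{[(tert-butyldiphenylsilyl)oxy]methyl}-9,11-dihydroxy-9-methylundeca-1,5-dien-3-yl 2-(bromomethyl)prop-2-enoate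
Conditions: AcOH/THF/H2O 4:1:1, 25 °C
Reagents that add atoms: none
Why: Acid-catalysed ketal hydrolysis, in which the strained 4,4-disubstituted isopropylidene ketal is cleaved under conditions mild enough for the TBDPS ether, the allylic ester and the allylic bromide.

Step 11
Reactants: 16 (3S,5E,9R)-5-{[(tert-butyldiphenylsilyl)oxy]methyl}-9,11-dihydroxy-9-methylundeca-1,5-dien-3-yl 2-(bromomethyl)prop-2-enoate
Product: 17 (3S,5E,9R)-5-{[(tert-butyldiphenylsilyl)oxy]methyl}-9-hydroxy-9-methyl-11-oxoundeca-1,5-dien-3-yl 2-(bromomethyl)prop-2-enoate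
Conditions: Dess–Martin periodinane (1.3 equiv), NaHCO3, CH2Cl2, 0 → 25 °C; used crude
Reagents that add atoms: none
Why: Dess–Martin oxidation, in which only the primary alcohol can be oxidised, giving the C8 aldehyde next to the untouched tertiary carbinol.

Step 12
Reactants: 17 (3S,5E,9R)-5-{[(tert-butyldiphenylsilyl)oxy]methyl}-9-hydroxy-9-methyl-11-oxoundeca-1,5-dien-3-yl 2-(bromomethyl)prop-2-enoate
Product: 19 (3aS,4R,6R,9E,11aS)-10-{[(tert-butyldiphenylsilyl)oxy]methyl}-4,6-dihydroxy-6-methyl-3-methylidene-3a,4,5,6,7,8,11,11a-octahydrocyclodeca[b]furan-2(3H)-one, via bromomethyl butenolide aldehyde 18 (not isolated)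
Conditions: RuCl2(H2IMes)(=CH-C6H4-2-OiPr) (second-generation Hoveyda–Grubbs catalyst, 5 mol %; H2IMes = 1,3-dimesitylimidazolidin-2-ylidene), toluene (0.005 M), 70 °C; then concentrate in the same flask, THF/H2O 3:1 (0.003 M), In powder (3 equiv), 25 °C
Reagents that add atoms: none
Why: Proposed new method: ring-closing metathesis between the C6 vinyl group and the 2-(bromomethyl)acrylate first closes the butenolide 18, and indium then turns its allylic bromide into a water-tolerant allylindium that adds through its γ-carbon (C7) to the tethered aldehyde in a vinylogous Barbier allylation, closing the ten-membered ring and moving the double bond to the exocyclic C11=C13 position; approach of the aldehyde anti to the C5 chain on C6 gives the trans-fused lactone and a chair Zimmerman–Traxler transition state with the aldehyde substituent equatorial gives the 8R carbinol, the closest known reactions being the intermolecular indium or zinc Barbier allylation of aldehydes with 3-(bromomethyl)furan-2(5H)-one and the macrocyclic chromium-mediated Barbier closure of 2-(bromomethyl)acrylates used for germacranolides.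

Step 13
Reactants: 20 (E)-crotonaldehyde
Product: 22 (Z)-2-bromobut-2-enal, via 2,3-dibromobutanal 21 (not isolated)
Conditions: Br2 (1.0 equiv), CH2Cl2, 0 °C; then Et3N (1.2 equiv), 0 → 25 °C
Reagents that add atoms: bromine (BrBr)
Why: Bromination–dehydrobromination, in which Br2 adds across the C=C bond and Et3N then removes the acidic α-hydrogen with loss of the β-bromide (E1cB) to give the more stable (Z)-2-bromo enal with the methyl group cis to bromine.

Step 14
Reactants: 22 (Z)-2-bromobut-2-enal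
Product: 23 (Z)-2-bromobut-2-en-1-ol
Conditions: NaBH4, CeCl3·7H2O, MeOH, 0 °C
Reagents that add atoms: none
Why: Luche reduction, which reduces the aldehyde in the 1,2-sense and leaves the vinyl bromide and the alkene geometry unchanged.

Step 15
Reactants: 23 (Z)-2-bromobut-2-en-1-ol
Product: 25 (Z)-2-(hydroxymethyl)but-2-enoic acid, via dilithiated alkenyl alkoxide 24 (not isolated)
Conditions: t-BuLi (3.1 equiv), Et2O, −78 °C; then CO2, −78 → 0 °C; aq HCl
Reagents that add atoms: carbon dioxide (O=C=O)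
Why: Bromine–lithium exchange followed by carboxylation, in which the alkenyllithium formed on the lithium alkoxide is configurationally stable at −78 °C and is trapped by CO2 with retention, so the carboxyl group ends up cis to the methyl group.

Step 16
Reactants: 25 (Z)-2-(hydroxymethyl)but-2-enoic acid
Product: 26 (Z)-2-(acetoxymethyl)but-2-enoic acid
Conditions: Ac2O (1.5 equiv), pyridine, DMAP (cat.), CH2Cl2, 0 → 25 °C; then H2O
Reagents that add atoms: acetic anhydride (CC(=O)OC(C)=O)
Why: O-Acetylation (nucleophilic acyl substitution) of the primary allylic hydroxyl, any mixed anhydride formed at the carboxyl group being hydrolysed on aqueous work-up.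

Step 17
Reactants: 19 (3aS,4R,6R,9E,11aS)-10-{[(tert-butyldiphenylsilyl)oxy]methyl}-4,6-dihydroxy-6-methyl-3-methylidene-3a,4,5,6,7,8,11,11a-octahydrocyclodeca[b]furan-2(3H)-one; 26 (Z)-2-(acetoxymethyl)but-2-enoic acid
Product: 27 (3aR,4S,6R,9E,11aS)-10-{[(tert-butyldiphenylsilyl)oxy]methyl}-6-hydroxy-6-methyl-3-methylidene-2-oxo-2,3,3a,4,5,6,7,8,11,11a-decahydrocyclodeca[b]furan-4-yl (2Z)-2-(acetoxymethyl)but-2-enoate
Conditions: PPh3 (2.5 equiv), DIAD (2.5 equiv), toluene, 0 → 25 °C
Reagents that add atoms: none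
Why: Mitsunobu esterification, in which the carboxylate displaces the C8 oxyphosphonium in an SN2 reaction that inverts C8 from R to S and installs the side chain at once, while the tertiary C10 hydroxyl is too hindered to react.

Step 18
Reactants: 27 (3aR,4S,6R,9E,11aS)-10-{[(tert-butyldiphenylsilyl)oxy]methyl}-6-hydroxy-6-methyl-3-methylidene-2-oxo-2,3,3a,4,5,6,7,8,11,11a-decahydrocyclodeca[b]furan-4-yl (2Z)-2-(acetoxymethyl)but-2-enoate
Product: 28 (3aR,4S,6R,9E,11aS)-6-hydroxy-10-(hydroxymethyl)-6-methyl-3-methylidene-2-oxo-2,3,3a,4,5,6,7,8,11,11a-decahydrocyclodeca[b]furan-4-yl (2Z)-2-(acetoxymethyl)but-2-enoate (CNP0313132.1)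
Conditions: HF·pyridine, pyridine, THF, 0 → 25 °C
Reagents that add atoms: none
Why: Fluoride-mediated silyl ether cleavage, in which buffered HF·pyridine removes the TBDPS group without transesterifying the two esters or adding to the α-methylene lactone.

**Compound list**
1 | rac-2-vinyloxirane (racemic butadiene monoepoxide) | C=CC1CO1 | starting material
2 | (R)-2-vinyloxirane | C=C[C@@H]1CO1 | intermediate
3 | triethyl phosphonoacetate | CCOC(=O)CP(=O)(OCC)OCC | starting material
4 | diethyl [(5S)-5-ethenyl-2-oxooxolan-3-yl]phosphonate (both C3 epimers) | C=C[C@@H]1CC(P(=O)(OCC)OCC)C(=O)O1 | intermediate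
5 | (R)-(−)-linalool, (3R)-3,7-dimethylocta-1,6-dien-3-ol | CC(C)=CCC[C@@](C)(O)C=C | starting material
6 | 9-[(3S)-3-hydroxy-3,7-dimethyloct-6-en-1-yl]-9-borabicyclo[3.3.1]nonane (same spatial arrangement as 5; formed in the flask) | CC(C)=CCC[C@@](C)(O)CCB1C2CCCC1CCC2 | intermediate
7 | (3R)-3,7-dimethyloct-6-ene-1,3-diol | CC(C)=CCC[C@@](C)(O)CCO | intermediate
8 | (4R)-2,2,4-trimethyl-4-(4-methylpent-3-en-1-yl)-1,3-dioxane | CC(C)=CCC[C@]1(C)CCOC(C)(C)O1 | intermediate
9 | 3,3-dimethyl-5-{2-[(4R)-2,2,4-trimethyl-1,3-dioxan-4-yl]ethyl}-1,2,4-trioxolane (secondary ozonide, both C5 epimers; formed in the flask) | CC1(C)OOC(CC[C@]2(C)CCOC(C)(C)O2)O1 | intermediate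
10 | 3-[(4R)-2,2,4-trimethyl-1,3-dioxan-4-yl]propanal | O=CCC[C@]1(C)CCOC(C)(C)O1 | intermediate
11 | (3E,5S)-5-ethenyl-3-{3-[(4R)-2,2,4-trimethyl-1,3-dioxan-4-yl]propylidene}oxolan-2-one | C=C[C@@H]1C/C(=C\CC[C@]2(C)CCOC(C)(C)O2)C(=O)O1 | intermediate
12 | (2E)-2-[(2S)-2-hydroxybut-3-en-1-yl]-5-[(4R)-2,2,4-trimethyl-1,3-dioxan-4-yl]pent-2-en-1-ol | C=C[C@@H](O)C/C(CO)=C\CC[C@]1(C)CCOC(C)(C)O1 | intermediate
13 | (3S,5E)-5-{[(tert-butyldiphenylsilyl)oxy]methyl}-8-[(4R)-2,2,4-trimethyl-1,3-dioxan-4-yl]octa-1,5-dien-3-ol | C=C[C@@H](O)C/C(CO[Si](c1ccccc1)(c2ccccc2)C(C)(C)C)=C\CC[C@]3(C)CCOC(C)(C)O3 | intermediate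
14 | 2-(bromomethyl)acrylic acid | C=C(CBr)C(=O)O | starting material
15 | (3S,5E)-5-{[(tert-butyldiphenylsilyl)oxy]methyl}-8-[(4R)-2,2,4-trimethyl-1,3-dioxan-4-yl]octa-1,5-dien-3-yl 2-(bromomethyl)prop-2-enoate | C=C[C@@H](OC(=O)C(=C)CBr)C/C(CO[Si](c1ccccc1)(c2ccccc2)C(C)(C)C)=C\CC[C@]3(C)CCOC(C)(C)O3 | intermediate
16 | (3S,5E,9R)-5-{[(tert-butyldiphenylsilyl)oxy]methyl}-9,11-dihydroxy-9-methylundeca-1,5-dien-3-yl 2-(bromomethyl)prop-2-enoate | C=C[C@@H](OC(=O)C(=C)CBr)C/C(CO[Si](c1ccccc1)(c2ccccc2)C(C)(C)C)=C\CC[C@@](C)(O)CCO | intermediate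
17 | (3S,5E,9R)-5-{[(tert-butyldiphenylsilyl)oxy]methyl}-9-hydroxy-9-methyl-11-oxoundeca-1,5-dien-3-yl 2-(bromomethyl)prop-2-enoate | C=C[C@@H](OC(=O)C(=C)CBr)C/C(CO[Si](c1ccccc1)(c2ccccc2)C(C)(C)C)=C\CC[C@@](C)(O)CC=O | intermediate
18 | (5S)-3-(bromomethyl)-5-[(2E,6R)-2-{[(tert-butyldiphenylsilyl)oxy]methyl}-6-hydroxy-6-methyl-8-oxooct-2-en-1-yl]furan-2(5H)-one (formed in the flask) | BrCC1=C[C@H](C/C(CO[Si](c2ccccc2)(c3ccccc3)C(C)(C)C)=C\CC[C@@](C)(O)CC=O)OC1=O | intermediate
19 | (3aS,4R,6R,9E,11aS)-10-{[(tert-butyldiphenylsilyl)oxy]methyl}-4,6-dihydroxy-6-methyl-3-methylidene-3a,4,5,6,7,8,11,11a-octahydrocyclodeca[b]furan-2(3H)-one (germacrane locants 6S,7S,8R,10R) | C=C1C(=O)O[C@H]2C/C(CO[Si](c3ccccc3)(c4ccccc4)C(C)(C)C)=C\CC[C@@](C)(O)C[C@@H](O)[C@H]12 | intermediate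
20 | (E)-crotonaldehyde | C/C=C/C=O | starting material
21 | 2,3-dibromobutanal (mixture of diastereomers; formed in the flask) | CC(Br)C(Br)C=O | intermediate
22 | (Z)-2-bromobut-2-enal | C/C=C(\Br)C=O | intermediate
23 | (Z)-2-bromobut-2-en-1-ol | C/C=C(\Br)CO | intermediate
24 | lithium 2-lithiobut-2-en-1-olate with lithium cis to the methyl group (formed in the flask) | C/C=C(\[Li])CO[Li] | intermediate
25 | (Z)-2-(hydroxymethyl)but-2-enoic acid | C/C=C(\C(=O)O)CO | intermediate
26 | (Z)-2-(acetoxymethyl)but-2-enoic acid | C/C=C(\C(=O)O)COC(C)=O | intermediate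
27 | (3aR,4S,6R,9E,11aS)-10-{[(tert-butyldiphenylsilyl)oxy]methyl}-6-hydroxy-6-methyl-3-methylidene-2-oxo-2,3,3a,4,5,6,7,8,11,11a-decahydrocyclodeca[b]furan-4-yl (2Z)-2-(acetoxymethyl)but-2-enoate | C=C1C(=O)O[C@H]2C/C(CO[Si](c3ccccc3)(c4ccccc4)C(C)(C)C)=C\CC[C@@](C)(O)C[C@H](OC(=O)/C(=C\C)COC(C)=O)[C@H]12 | intermediate
28 | (3aR,4S,6R,9E,11aS)-6-hydroxy-10-(hydroxymethyl)-6-methyl-3-methylidene-2-oxo-2,3,3a,4,5,6,7,8,11,11a-decahydrocyclodeca[b]furan-4-yl (2Z)-2-(acetoxymethyl)but-2-enoate (germacrane locants 6S,7R,8S,10R) | C=C1C(=O)O[C@H]2C/C(CO)=C\CC[C@@](C)(O)C[C@H](OC(=O)/C(=C\C)COC(C)=O)[C@H]12 | target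

**Step count and risks**
Total step count: 18 (steps 1–2 phosphonate branch, steps 3–12 main line, steps 13–16 acid branch, steps 17–18 end game).
Longest linear sequence: 12 steps, from 5 to 28 through steps 3–12, 17 and 18.

Most likely to fail, 1: step 12. The metathesis has to tolerate an allylic bromide and a free aldehyde. The ten-membered closure competes with protonolysis and oligomerisation of the allylindium. The facial and C8 selectivities rest on a transition-state argument without direct precedent in a macrocyclisation. Fallback, setting out from 16: ring-closing metathesis with the same ruthenium catalyst gives the bromomethyl butenolide diol F1. Bu3SnSnBu3 with Pd(PPh3)4 (THF, 50 °C) converts the allylic bromide into the allylstannane diol F2. SO3·pyridine/DMSO/i-Pr2NEt oxidises the primary alcohol to the stannane aldehyde F3. BF3·OEt2 (CH2Cl2, −78 °C, high dilution) then closes the ten-membered ring through an open antiperiplanar transition state, which is syn-selective and gives the (8S)-alcohol F4 directly. Yamaguchi esterification of F4 with 26 (2,4,6-trichlorobenzoyl chloride, Et3N, DMAP; retention) comes back to the route at 27.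

Most likely to fail, 2: step 17. The C8 carbinol sits in a medium ring next to the C7 methine, so elimination or lack of reaction can compete with SN2 inversion, and PPh3 can add to the α-methylene lactone. Fallback, setting out from 19: chloromethanesulfonyl chloride and pyridine (0 °C) give the (8R)-chloromethanesulfonate F5. This is displaced with inversion by the caesium salt of 26 (made from 26 and Cs2CO3; 18-crown-6, toluene, 60 °C), coming back to the route at 27.

Most likely to fail, 3: step 10. The acyclic 2-(bromomethyl)acrylate is both an allylic bromide and a Michael acceptor, and may not survive aqueous acid. Fallback, setting out from 13: the ketal is hydrolysed before the acrylate is installed (AcOH/THF/H2O) to give the triol F6. Its primary hydroxyl alone is oxidised with TEMPO (cat.), N-chlorosuccinimide and Bu4NCl in buffered CH2Cl2/H2O to the hydroxy aldehyde F7. The remaining secondary allylic hydroxyl is then esterified with 14 (DCC, cat. DMAP, −20 °C), coming back to the route at 17 and bypassing step 11.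

**Further compounds**
F1 | step 12 | (5S)-3-(bromomethyl)-5-[(2E,6R)-2-{[(tert-butyldiphenylsilyl)oxy]methyl}-6,8-dihydroxy-6-methyloct-2-en-1-yl]furan-2(5H)-one | BrCC1=C[C@H](C/C(CO[Si](c2ccccc2)(c3ccccc3)C(C)(C)C)=C\CC[C@@](C)(O)CCO)OC1=O
F2 | step 12 | (5S)-5-[(2E,6R)-2-{[(tert-butyldiphenylsilyl)oxy]methyl}-6,8-dihydroxy-6-methyloct-2-en-1-yl]-3-[(tributylstannyl)methyl]furan-2(5H)-one | CCCC[Sn](CCCC)(CCCC)CC1=C[C@H](C/C(CO[Si](c2ccccc2)(c3ccccc3)C(C)(C)C)=C\CC[C@@](C)(O)CCO)OC1=O
F3 | step 12 | (5S)-5-[(2E,6R)-2-{[(tert-butyldiphenylsilyl)oxy]methyl}-6-hydroxy-6-methyl-8-oxooct-2-en-1-yl]-3-[(tributylstannyl)methyl]furan-2(5H)-one | CCCC[Sn](CCCC)(CCCC)CC1=C[C@H](C/C(CO[Si](c2ccccc2)(c3ccccc3)C(C)(C)C)=C\CC[C@@](C)(O)CC=O)OC1=O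
F4 | step 12 | (3aS,4S,6R,9E,11aS)-10-{[(tert-butyldiphenylsilyl)oxy]methyl}-4,6-dihydroxy-6-methyl-3-methylidene-3a,4,5,6,7,8,11,11a-octahydrocyclodeca[b]furan-2(3H)-one | C=C1C(=O)O[C@H]2C/C(CO[Si](c3ccccc3)(c4ccccc4)C(C)(C)C)=C\CC[C@@](C)(O)C[C@H](O)[C@H]12
F5 | step 17 | (3aR,4R,6R,9E,11aS)-10-{[(tert-butyldiphenylsilyl)oxy]methyl}-6-hydroxy-6-methyl-3-methylidene-2-oxo-2,3,3a,4,5,6,7,8,11,11a-decahydrocyclodeca[b]furan-4-yl chloromethanesulfonate | C=C1C(=O)O[C@H]2C/C(CO[Si](c3ccccc3)(c4ccccc4)C(C)(C)C)=C\CC[C@@](C)(O)C[C@@H](OS(=O)(=O)CCl)[C@H]12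
F6 | step 10 | (3S,5E,9R)-5-{[(tert-butyldiphenylsilyl)oxy]methyl}-9-methylundeca-1,5-diene-3,9,11-triol | C=C[C@@H](O)C/C(CO[Si](c1ccccc1)(c2ccccc2)C(C)(C)C)=C\CC[C@@](C)(O)CCO
F7 | step 10 | (3R,6E,9S)-7-{[(tert-butyldiphenylsilyl)oxy]methyl}-3,9-dihydroxy-3-methylundeca-6,10-dienal | C=C[C@@H](O)C/C(CO[Si](c1ccccc1)(c2ccccc2)C(C)(C)C)=C\CC[C@@](C)(O)CC=O
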